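**Plan**

- Retrosynthesis: an acetonide and a silyl ether are taken off first. The cyclohexene (numbered as in compound 14) is then cut at two bonds at once, C1–C6 (quaternary carbinol to CH=) and C3–C4 (CH(OH) to CH(O-acyl)). This [3+3] cut gives a C1–C2–C3 piece that is C2–C3–C4 of D-fructose, and a three-carbon (E)-3-silyloxyallyl-1,1-diboron reagent.
- Enabling feature: the tertiary C1–OH and the secondary C2–OH are cis, so both fit into one dioxolane ring. In that form C1 is the anomeric ketal carbon of a 2,3-O-isopropylidene fructose. It is a ketone equivalent that can stand next to a free aldehyde at C3 without forming a β-dicarbonyl system, and the dioxolane forces cis ring fusion when C1–C6 closes.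
- Forward, pieces: diacetone fructose is benzoylated, freed at O4/O5 and cleaved by periodate to the aldehyde ketal. A silyl propargyl ether is turned into the allyl diboron reagent in three steps.
- Forward, ring: acid-catalysed allylboration of the aldehyde forms C3–C4. Ionization of the ketal and attack of the (Z)-alkenylboronate then forms C1–C6 in the same flask. The carbocycle takes the place of the pyranose ring, with O6–C6–C5 of the sugar replaced by CH=CH–CH(OSi).
- Endgame: desilylation, orthoester-mediated benzoylation of the allylic hydroxyl, acetonide hydrolysis.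
- Stereochemistry: C2 is C3 of D-fructose; C1 follows from the cis fusion to the dioxolane; C3 is set by the chiral phosphoric acid; C4 by the (E)-enol ether in the chair transition state (anti).

Key step: step 7

Assumption: the (R)-enantiomer of the phosphoric acid is assigned by analogy with simple aldehydes; should the facial sense on the sugar aldehyde be the opposite one, its mirror image is used.

**Route**

Step 1
Reactants: 1 2,3:4,5-di-O-isopropylidene-β-D-fructopyranose
Product: 2 1-O-benzoyl-2,3:4,5-di-O-isopropylidene-β-D-fructopyranose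
Conditions: BzCl, pyridine, DMAP (cat.), CH2Cl2, 0 °C → rt
Reagents that add atoms: benzoyl chloride O=C(Cl)c1ccccc1
Why: DMAP-catalysed acylation (nucleophilic acyl substitution) of the only free hydroxyl, the primary C1–OH; no stereocenter is touched.

Step 2
Reactants: 2 1-O-benzoyl-2,3:4,5-di-O-isopropylidene-β-D-fructopyranose
Product: 3 1-O-benzoyl-2,3-O-isopropylidene-β-D-fructopyranose
Conditions: AcOH/H2O (4:1), 40 °C, stopped when 2 is consumed
Reagents that add atoms: none
Why: selective acid hydrolysis of an acetal, in which the 4,5-O-isopropylidene group on two ordinary ring oxygens should cleave faster than the 2,3-acetal that contains the anomeric oxygen and is deactivated by the ring oxygen and the C1 ester; all stereocenters stay.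

Step 3
Reactants: 3 1-O-benzoyl-2,3-O-isopropylidene-β-D-fructopyranose
Product: 4 [(4S,5S)-5-formyl-2,2-dimethyl-4-(2-oxoethoxy)-1,3-dioxolan-4-yl]methyl benzoate
Conditions: NaIO4, THF/H2O, 0 °C → rt; azeotropic drying with toluene, used crude
Reagents that add atoms: none
Why: Malaprade glycol cleavage of the cis-4,5-diol opens the pyranose to a dialdehyde in which the former anomeric carbon is still a ketal, so the aldehyde from C4 is not part of a β-dicarbonyl system and the adjacent stereocenter keeps its configuration.

Step 4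
Reactants: 5 tert-butyldimethyl(prop-2-yn-1-yloxy)silane
Product: 6 tert-butyldimethyl{[3-(4,4,5,5-tetramethyl-1,3,2-dioxaborolan-2-yl)prop-2-yn-1-yl]oxy}silane
Conditions: n-BuLi, THF, −78 °C; i-PrOBpin, −78 °C; then HCl·Et2O, −78 °C → rt
Reagents that add atoms: 2-isopropoxy-4,4,5,5-tetramethyl-1,3,2-dioxaborolane CC(C)OB1OC(C)(C)C(C)(C)O1
Why: deprotonation of the terminal alkyne, borylation of the acetylide and collapse of the ate complex with anhydrous acid, the standard alkynylboronate synthesis; no stereocenter.

Step 5
Reactants: 6 tert-butyldimethyl{[3-(4,4,5,5-tetramethyl-1,3,2-dioxaborolan-2-yl)prop-2-yn-1-yl]oxy}silane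
Product: 7 {[3,3-bis(4,4,5,5-tetramethyl-1,3,2-dioxaborolan-2-yl)prop-2-en-1-yl]oxy}(tert-butyl)dimethylsilane
Conditions: HBpin, Cp2Zr(H)Cl (10 mol %), Et3N (10 mol %), CH2Cl2, rt → 40 °C
Reagents that add atoms: pinacolborane B1OC(C)(C)C(C)(C)O1
Why: zirconocene-hydride-catalysed syn-hydroboration of an alkynylboronate, in which the metal, and after transmetalation the boron, should go to the carbon that already carries boron, as in the hydrozirconation of alkynylboronates; this gives the 1,1-diborylalkene.

Step 6
Reactants: 7 {[3,3-bis(4,4,5,5-tetramethyl-1,3,2-dioxaborolan-2-yl)prop-2-en-1-yl]oxy}(tert-butyl)dimethylsilane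
Product: 8 {[(E)-3,3-bis(4,4,5,5-tetramethyl-1,3,2-dioxaborolan-2-yl)prop-1-en-1-yl]oxy}(tert-butyl)dimethylsilane
Conditions: [Ir(cod)(PPh2Me)2]PF6 (3 mol %, activated with H2, then degassed), THF, rt
Reagents that add atoms: none
Why: iridium-hydride-catalysed 1,3-hydrogen shift (allyl silyl ether to silyl enol ether isomerization), a reaction type known for 3-silyloxy-1-propenylboronates, should move the double bond out of the diboryl position and give the (E)-enol ether.

Step 7
Reactants: 4 [(4S,5S)-5-formyl-2,2-dimethyl-4-(2-oxoethoxy)-1,3-dioxolan-4-yl]methyl benzoate; 8 {[(E)-3,3-bis(4,4,5,5-tetramethyl-1,3,2-dioxaborolan-2-yl)prop-1-en-1-yl]oxy}(tert-butyl)dimethylsilane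
Product: 10 [(3aS,4S,5R,7aS)-5-[(tert-butyldimethylsilyl)oxy]-4-hydroxy-2,2-dimethyl-3a,4,5,7a-tetrahydro-1,3-benzodioxol-7a-yl]methyl benzoate, via bis-allylboration adduct 9 (not isolated)
Conditions: 8 (2.3 equiv), (R)-TRIP [(R)-3,3′-bis(2,4,6-triisopropylphenyl)-1,1′-binaphthyl-2,2′-diyl hydrogen phosphate] (10 mol %), 4 Å MS, toluene, −40 °C → rt; then TMSOTf (20 mol %), CH2Cl2, −40 → 0 °C, same flask; aq. NaHCO3
Reagents that add atoms: none
Why: Proposed new method: a [3+3] annulation with two bond-forming events in one flask; first the prochiral allyl-1,1-diboronate adds to the dioxolane-bound aldehyde of 4 through a phosphoric-acid-bound chair (Zimmerman–Traxler) transition state, which joins the silyloxy-bearing carbon to the aldehyde carbon and leaves a (Z)-alkenylboronate because the spectator boryl group sits axial, and then TMSOTf ionizes the exocyclic C–O bond of the ketal and the boron-bearing alkene carbon attacks the dioxolanyl oxocarbenium ion, with boron passing to the departing alkoxide, which joins the alkene to the fully substituted carbon. The closest known reaction types are the acid-catalysed allylboration of aldehydes with α-boryl allylboronates, the Petasis-type transfer of alkenyl groups from boronates to oxocarbenium ions made from acetals, and the vinylsilane-terminated oxocarbenium cyclization; their combination on a masked keto aldehyde is not known. The cyclohexene closes in the 6-endo mode with respect to the alkenylboronate, and because the three-atom tether can reach only the face of the cation that carries the side chain, the new ring is cis-fused to the dioxolane, which fixes the quaternary carbon relative to the fructose-derived stereocenter. The carbinol carbon is set by the chiral acid (the Felkin–Anh bias of the aldehyde is not relied upon) and the silyloxy carbon by the (E)-enol ether in the chair, which gives the anti pair. The step needs ionization at the ketal oxygen of the glycolaldehyde-derived arm and not at the acetonide, which its exocyclic position and the participating benzoate on the neighbouring CH2 should secure, and it needs the (Z)-alkene, which the axial boryl group secures; the second aldehyde of 4 only takes up a second equivalent of 8 and leaves with the arm.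

Step 8
Reactants: 10 [(3aS,4S,5R,7aS)-5-[(tert-butyldimethylsilyl)oxy]-4-hydroxy-2,2-dimethyl-3a,4,5,7a-tetrahydro-1,3-benzodioxol-7a-yl]methyl benzoate
Product: 11 [(3aS,4R,5R,7aS)-4,5-dihydroxy-2,2-dimethyl-3a,4,5,7a-tetrahydro-1,3-benzodioxol-7a-yl]methyl benzoate
Conditions: HF·pyridine, pyridine, THF, 0 °C → rt
Reagents that add atoms: none
Why: fluoride cleavage of the secondary silyl ether under buffered acidic conditions that should leave the acetonide and the primary benzoate in place; no stereocenter changes.

Step 9
Reactants: 11 [(3aS,4R,5R,7aS)-4,5-dihydroxy-2,2-dimethyl-3a,4,5,7a-tetrahydro-1,3-benzodioxol-7a-yl]methyl benzoate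
Product: 13 [(3aS,4R,5R,7aS)-5-(benzoyloxy)-4-hydroxy-2,2-dimethyl-3a,4,5,7a-tetrahydro-1,3-benzodioxol-7a-yl]methyl benzoate, via cyclic orthobenzoate 12 (not isolated)
Conditions: PhC(OMe)3, CSA (cat.), CH2Cl2, rt; then AcOH/H2O (4:1), rt
Reagents that add atoms: trimethyl orthobenzoate COC(OC)(OC)c1ccccc1; water O
Why: acid-catalysed orthoester exchange ties the cis-diol into a cyclic orthobenzoate, and mild aqueous acid opens it to the axial ester and the equatorial alcohol; in the preferred half-chair (CH2OBz pseudoequatorial) the allylic oxygen is pseudoaxial, so the benzoate should end up on the allylic oxygen.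

Step 10
Reactants: 13 [(3aS,4R,5R,7aS)-5-(benzoyloxy)-4-hydroxy-2,2-dimethyl-3a,4,5,7a-tetrahydro-1,3-benzodioxol-7a-yl]methyl benzoate
Product: 14 [(1S,2S,3S,4R)-4-(benzoyloxy)-1,2,3-trihydroxycyclohex-5-en-1-yl]methyl benzoate
Conditions: TFA/H2O (9:1), CH2Cl2, 0 °C
Reagents that add atoms: none
Why: acid hydrolysis of the isopropylidene acetal at low temperature, a standard last step for cis-diol acetonides; the two esters and all four stereocenters are retained.

**Compound list**

1 | 2,3:4,5-di-O-isopropylidene-β-D-fructopyranose | OC[C@@]12OC[C@H]3OC(C)(C)O[C@H]3[C@@H]1OC(C)(C)O2 | starting material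
2 | 1-O-benzoyl-2,3:4,5-di-O-isopropylidene-β-D-fructopyranose | O=C(OC[C@@]12OC[C@H]3OC(C)(C)O[C@H]3[C@@H]1OC(C)(C)O2)c1ccccc1 | intermediate
3 | 1-O-benzoyl-2,3-O-isopropylidene-β-D-fructopyranose | O=C(OC[C@@]12OC[C@@H](O)[C@@H](O)[C@@H]1OC(C)(C)O2)c1ccccc1 | intermediate
4 | [(4S,5S)-5-formyl-2,2-dimethyl-4-(2-oxoethoxy)-1,3-dioxolan-4-yl]methyl benzoate | O=C(OC[C@@]1(OCC=O)[C@H](C=O)OC(C)(C)O1)c1ccccc1 | intermediate
5 | tert-butyldimethyl(prop-2-yn-1-yloxy)silane | C#CCO[Si](C)(C)C(C)(C)C | starting material
6 | tert-butyldimethyl{[3-(4,4,5,5-tetramethyl-1,3,2-dioxaborolan-2-yl)prop-2-yn-1-yl]oxy}silane | CC(C)(C)[Si](C)(C)OCC#CB1OC(C)(C)C(C)(C)O1 | intermediate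
7 | {[3,3-bis(4,4,5,5-tetramethyl-1,3,2-dioxaborolan-2-yl)prop-2-en-1-yl]oxy}(tert-butyl)dimethylsilane | CC(C)(C)[Si](C)(C)OCC=C(B1OC(C)(C)C(C)(C)O1)B1OC(C)(C)C(C)(C)O1 | intermediate
8 | {[(E)-3,3-bis(4,4,5,5-tetramethyl-1,3,2-dioxaborolan-2-yl)prop-1-en-1-yl]oxy}(tert-butyl)dimethylsilane | CC(C)(C)[Si](C)(C)O/C=C/C(B1OC(C)(C)C(C)(C)O1)B1OC(C)(C)C(C)(C)O1 | intermediate
9 | bis-allylboration adduct of 4: each aldehyde converted into a CH(OBpin)–CH(OTBS)–CH=CH–Bpin unit, (Z)-alkene, anti, carbinol carbons S and silyloxy carbons R | O=C(OC[C@@]1(OC[C@H](OB2OC(C)(C)C(C)(C)O2)[C@H](O[Si](C)(C)C(C)(C)C)/C=C\B2OC(C)(C)C(C)(C)O2)[C@H]([C@H](OB2OC(C)(C)C(C)(C)O2)[C@H](O[Si](C)(C)C(C)(C)C)/C=C\B2OC(C)(C)C(C)(C)O2)OC(C)(C)O1)c1ccccc1 | intermediate (not isolated)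
10 | [(3aS,4S,5R,7aS)-5-[(tert-butyldimethylsilyl)oxy]-4-hydroxy-2,2-dimethyl-3a,4,5,7a-tetrahydro-1,3-benzodioxol-7a-yl]methyl benzoate | O=C(OC[C@@]12C=C[C@@H](O[Si](C)(C)C(C)(C)C)[C@@H](O)[C@@H]1OC(C)(C)O2)c1ccccc1 | intermediate
11 | [(3aS,4R,5R,7aS)-4,5-dihydroxy-2,2-dimethyl-3a,4,5,7a-tetrahydro-1,3-benzodioxol-7a-yl]methyl benzoate | O=C(OC[C@@]12C=C[C@@H](O)[C@@H](O)[C@@H]1OC(C)(C)O2)c1ccccc1 | intermediate
12 | cyclic orthobenzoate of 11 (2-methoxy-2-phenyl-1,3-dioxolane fused at the two former hydroxyl carbons; both epimers at the orthoester carbon) | O=C(OC[C@@]12C=C[C@H]3OC(OC)(c4ccccc4)O[C@H]3[C@@H]1OC(C)(C)O2)c1ccccc1 | intermediate (not isolated)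
13 | [(3aS,4R,5R,7aS)-5-(benzoyloxy)-4-hydroxy-2,2-dimethyl-3a,4,5,7a-tetrahydro-1,3-benzodioxol-7a-yl]methyl benzoate | O=C(OC[C@@]12C=C[C@@H](OC(=O)c3ccccc3)[C@@H](O)[C@@H]1OC(C)(C)O2)c1ccccc1 | intermediate
14 | [(1S,2S,3S,4R)-4-(benzoyloxy)-1,2,3-trihydroxycyclohex-5-en-1-yl]methyl benzoate | O=C(OC[C@@]1(O)C=C[C@@H](OC(=O)c2ccccc2)[C@@H](O)[C@@H]1O)c1ccccc1 | target

**Count**

Total steps: 10. Longest linear sequence: 7 steps (steps 1, 2, 3, 7, 8, 9, 10 from 1 to 14; the reagent branch through steps 4, 5, 6 is equally long).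

**Steps most likely to fail**

Step 7 (Proposed new method). What may go wrong: ionization at the acetonide in place of the arm oxygen; an alkenylboronate too weakly nucleophilic to trap the oxocarbenium ion before it decomposes; loss of facial control in the allylboration of the hindered aldehyde. The fallback uses known reactions and closes the ring by a chromium-mediated carbonyl addition to the unmasked ketone in place of the cationic closure. It sets out from 4 and 8. The allylboration is run as in step 7 but quenched with water, and the bis-adduct diol F1 is isolated. NIS in MeCN exchanges both boron groups for iodine with retention and should give the bis-(Z)-alkenyl iodide F2. Aqueous HCl in THF hydrolyses the ketal, which releases the arm and the acetonide and leaves the open-chain keto diol F3. An intramolecular Nozaki–Hiyama–Kishi reaction (CrCl2, NiCl2 cat., DMF) should close the ring to the triol F4, with chromium chelation between the ketone oxygen and the neighbouring hydroxyl expected to favour the cis-diol. 2-Methoxypropene with PPTS then ties the cis tertiary/secondary diol into the acetonide, and the route is rejoined at 10.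

Step 6. What may go wrong: the iridium hydride fails to insert into the trisubstituted 1,1-diborylalkene, or protodeboronation competes with the hydrogen shift. The fallback changes the order of events: the double bond is moved first on the less hindered mono-boron compound and the second boron is put in afterwards. It sets out from 5. Cp2Zr(H)Cl-catalysed hydroboration with pinacolborane should give the (E)-alkenylboronate F5. The same iridium catalyst moves the double bond to give the (E)-3-silyloxyallylboronate F6. Deprotonation α to boron with LiTMP (THF, −78 °C) and trapping with i-PrOBpin installs the second boron, and the route is rejoined at 8.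

Step 9. What may go wrong: loss of regiocontrol when the orthoester opens, or acyl migration between the two cis-vicinal oxygens under acid. The fallback uses protecting-group differentiation in place of the stereoelectronic opening. It sets out from 10. The free hydroxyl is chloroacetylated ((ClCH2CO)2O, pyridine) to the chloroacetate F7. HF·pyridine removes the silyl group to give the allylic alcohol F8. BzCl/pyridine gives the benzoate chloroacetate F9. Thiourea (NaHCO3, EtOH) removes the chloroacetate selectively, and the route is rejoined at 13.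

**Further compounds**

F1 | step 7 | bis-adduct diol: 9 with both O–Bpin groups hydrolysed to OH, alkenyl–Bpin groups kept | O=C(OC[C@@]1(OC[C@H](O)[C@H](O[Si](C)(C)C(C)(C)C)/C=C\B2OC(C)(C)C(C)(C)O2)[C@H]([C@H](O)[C@H](O[Si](C)(C)C(C)(C)C)/C=C\B2OC(C)(C)C(C)(C)O2)OC(C)(C)O1)c1ccccc1
F2 | step 7 | bis-(Z)-alkenyl iodide corresponding to F1 | O=C(OC[C@@]1(OC[C@H](O)[C@H](O[Si](C)(C)C(C)(C)C)/C=C\I)[C@H]([C@H](O)[C@H](O[Si](C)(C)C(C)(C)C)/C=C\I)OC(C)(C)O1)c1ccccc1
F3 | step 7 | (3S,4S,5R,6Z)-5-[(tert-butyldimethylsilyl)oxy]-3,4-dihydroxy-7-iodo-2-oxohept-6-en-1-yl benzoate | O=C(OCC(=O)[C@@H](O)[C@H](O)[C@H](O[Si](C)(C)C(C)(C)C)/C=C\I)c1ccccc1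
F4 | step 7 | [(1S,2S,3S,4R)-4-[(tert-butyldimethylsilyl)oxy]-1,2,3-trihydroxycyclohex-5-en-1-yl]methyl benzoate | O=C(OC[C@@]1(O)C=C[C@@H](O[Si](C)(C)C(C)(C)C)[C@@H](O)[C@@H]1O)c1ccccc1
F5 | step 6 | tert-butyldimethyl{[(E)-3-(4,4,5,5-tetramethyl-1,3,2-dioxaborolan-2-yl)prop-2-en-1-yl]oxy}silane | CC(C)(C)[Si](C)(C)OC/C=C/B1OC(C)(C)C(C)(C)O1
F6 | step 6 | tert-butyldimethyl{[(E)-3-(4,4,5,5-tetramethyl-1,3,2-dioxaborolan-2-yl)prop-1-en-1-yl]oxy}silane | CC(C)(C)[Si](C)(C)O/C=C/CB1OC(C)(C)C(C)(C)O1
F7 | step 9 | 10 with the free hydroxyl as its chloroacetate | O=C(OC[C@@]12C=C[C@@H](O[Si](C)(C)C(C)(C)C)[C@@H](OC(=O)CCl)[C@@H]1OC(C)(C)O2)c1ccccc1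
F8 | step 9 | chloroacetate with free allylic hydroxyl | O=C(OC[C@@]12C=C[C@@H](O)[C@@H](OC(=O)CCl)[C@@H]1OC(C)(C)O2)c1ccccc1
F9 | step 9 | allylic benzoate chloroacetate | O=C(OC[C@@]12C=C[C@@H](OC(=O)c3ccccc3)[C@@H](OC(=O)CCl)[C@@H]1OC(C)(C)O2)c1ccccc1
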